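**Plan**

- Numbering: each quinone ring is C1(=O), C2(OH), C3(CH3), C4(=O), C5 (ring–ring bond), C6 (arylethyl chain). Ring A carries the 2-methoxyphenylethyl chain; ring B (primed atoms) carries the phenylethyl chain.
- Enabling feature: C4–C5–C5'–C4' is a succinate backbone, and in each ring C6–C1–C2–C3 with its methyl is a β-substituted ethyl vinyl ketone. Each ring is therefore a 2-methylresorcinol that a 3+3 Michael–Claisen annulation can build and that is oxidised at C1 last.
- Cuts: the C1–O and C1'–O bonds (hydroxyquinone back to resorcinol); ring B at C5'–C6' and C3'–C4' (enone plus ring A arylacetate); ring A at C5–C6 and C3–C4 (enone plus triethyl ethane-1,1,2-tricarboxylate, the extra ester leaving as CO2); both enone C=C bonds (Horner–Wadsworth–Emmons).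
- Forward order: two enones; ring A (annulation, decarboxylation, aromatisation, esterification, benzylation); ring B annulated onto the ring A acetate; aromatisation, debenzylation, double oxidation. The ring–ring bond is the original succinate C–C bond, so no aryl–aryl coupling is needed.
- Stereochemistry: the target has no stereocentre. The sp3 centres at C5/C6 and C5'/C6' are transient, arise under thermodynamic control (trans expected) and are erased on aromatisation.

Key step: step 8

Remark: the target SMILES carries no stereodescriptor, so the hindered ring–ring axis is taken as racemic; cyclic 1,3-diones are drawn as one enol tautomer.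

**Route**

Step 1
Reactants: 1 3-phenylpropanal; 2 diethyl (2-oxobutyl)phosphonate
Product: 3 (E)-7-phenylhept-4-en-3-one
Conditions: Ba(OH)2, THF/H2O (40:1), rt
Reagents that add atoms: none
Why: Horner–Wadsworth–Emmons olefination of an enolisable aliphatic aldehyde with a stabilised β-ketophosphonate under mild hydroxide activation should give the E-enone selectively.

Step 2
Reactants: 4 3-(2-methoxyphenyl)propanoic acid
Product: 5 3-(2-methoxyphenyl)propan-1-ol
Conditions: BH3·SMe2, THF, 0 °C to rt; aqueous work-up
Reagents that add atoms: none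
Why: Borane reduction of a carboxylic acid to the primary alcohol is chemoselective and leaves the aryl methyl ether untouched.

Step 3
Reactants: 5 3-(2-methoxyphenyl)propan-1-ol
Product: 6 3-(2-methoxyphenyl)propanal
Conditions: PhI(OAc)2, TEMPO (2,2,6,6-tetramethylpiperidin-1-oxyl, 10 mol%), CH2Cl2, rt
Reagents that add atoms: none
Why: The nitroxyl-catalysed oxidation of a primary alcohol with PhI(OAc)2 stops at the aldehyde and tolerates the electron-rich arene.

Step 4
Reactants: 6 3-(2-methoxyphenyl)propanal; 2 diethyl (2-oxobutyl)phosphonate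
Product: 7 (E)-7-(2-methoxyphenyl)hept-4-en-3-one
Conditions: Ba(OH)2, THF/H2O (40:1), rt
Reagents that add atoms: none
Why: The same Horner–Wadsworth–Emmons olefination as in step 1 should deliver the second E-enone.

Step 5
Reactants: 7 (E)-7-(2-methoxyphenyl)hept-4-en-3-one; 8 triethyl ethane-1,1,2-tricarboxylate
Product: 12 2-{4-hydroxy-6-[2-(2-methoxyphenyl)ethyl]-3-methyl-2-oxocyclohex-3-en-1-yl}acetic acid (racemic diastereomer mixture), via keto triester 9 (not isolated), via dione diester 10 (not isolated), via dione diacid 11 (not isolated)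
Conditions: NaOEt, EtOH, reflux; then aq. NaOH, reflux; then HCl to pH 1, reflux
Reagents that add atoms: sodium hydroxide, [Na+].[OH-]
Why: In this malonate–enone Michael–Claisen annulation the malonate carbanion of 8 adds 1,4 to 7 (C5–C6), the ethyl ketone enolate acylates on a malonate ester in a six-membered Dieckmann-type closure (C3–C4) driven by irreversible deprotonation of the 2-methyl-1,3-dione, and saponification followed by acid-promoted loss of CO2 from the quaternary β-keto acid leaves the acetic acid arm on C5; the C5 and C6 centres form without control (trans expected after equilibration at C5) and are destroyed in step 6.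

Step 6
Reactants: 12 2-{4-hydroxy-6-[2-(2-methoxyphenyl)ethyl]-3-methyl-2-oxocyclohex-3-en-1-yl}acetic acid
Product: 14 methyl 2-{2,4-dihydroxy-6-[2-(2-methoxyphenyl)ethyl]-3-methylphenyl}acetate, via resorcinol acid 13 (not isolated)
Conditions: DDQ, 1,4-dioxane, reflux; filter, concentrate; then MeOH, H2SO4 (cat.), 50 °C
Reagents that add atoms: methanol, CO
Why: Quinone dehydrogenation of the cyclohexane-1,3-dione (hydride loss from C6 of the dienol, then tautomerisation) should give the 2-methylresorcinol and remove both sp3 centres, and Fischer esterification of the crude acid in acidic methanol secures the open methyl ester instead of a lactone with the neighbouring phenol.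

Step 7
Reactants: 14 methyl 2-{2,4-dihydroxy-6-[2-(2-methoxyphenyl)ethyl]-3-methylphenyl}acetate
Product: 15 methyl 2-{2,4-bis(benzyloxy)-6-[2-(2-methoxyphenyl)ethyl]-3-methylphenyl}acetate
Conditions: BnBr, K2CO3, DMF, 60 °C
Reagents that add atoms: benzyl bromide, BrCc1ccccc1
Why: Williamson etherification of both phenoxides in a dipolar aprotic solvent should proceed cleanly, since carbonate is too weak to enolise the arylacetate and the ester CH2 therefore stays untouched.

Step 8
Reactants: 15 methyl 2-{2,4-bis(benzyloxy)-6-[2-(2-methoxyphenyl)ethyl]-3-methylphenyl}acetate; 3 (E)-7-phenylhept-4-en-3-one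
Product: 17 trans-6-{2,4-bis(benzyloxy)-6-[2-(2-methoxyphenyl)ethyl]-3-methylphenyl}-3-hydroxy-2-methyl-5-(2-phenylethyl)cyclohex-2-en-1-one (racemic; enol form of the ring B cyclohexane-1,3-dione), via keto ester 16 (not isolated)
Conditions: KOt-Bu (2.2 equiv), THF, −20 °C, slow addition of 3; then 50 °C; aq. HCl work-up
Reagents that add atoms: none
Why: KOt-Bu converts 15 into its benzylic potassium ester enolate, which adds 1,4 to enone 3 (C5'–C6' bond) to give the enolate of keto ester 16; proton transfer moves the ketone enolate from C1' to C3', and this enolate acylates on the methyl ester (C3'–C4' bond) with loss of methoxide, the irreversible deprotonation of the resulting 2-methyl-1,3-dione pulling every preceding equilibrium forward. The closest known reaction type is the alkoxide-mediated Michael–Claisen (3+3) annulation of arylacetic or malonic esters with enones to 4,5-disubstituted cyclohexane-1,3-diones. Ring B closes in a 6-(enolexo)-exo-trig Claisen (Dieckmann-type) acylation. The C5' and C6' centres are set only relative to each other: C5' stays epimerisable (α to the ester, later α to the ketone), so equilibration should place the ring A arene and the phenylethyl chain trans and pseudo-equatorial, and no absolute control is needed because both centres are erased in step 9. The step needs conjugate instead of carbonyl addition and closure from C3' only; the stabilised, hindered benzylic enolate (whose 1,2-adduct can revert) secures the first and the impossibility of a four-membered closure from C1' the second, while the benzyl ethers keep ring A free of acidic OH groups. Slow addition of 3 to the preformed enolate in an aprotic medium limits self-condensation of the enolisable enone.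

Step 9
Reactants: 17 trans-6-{2,4-bis(benzyloxy)-6-[2-(2-methoxyphenyl)ethyl]-3-methylphenyl}-3-hydroxy-2-methyl-5-(2-phenylethyl)cyclohex-2-en-1-one
Product: 18 2',4'-bis(benzyloxy)-6'-[2-(2-methoxyphenyl)ethyl]-3,3'-dimethyl-6-(2-phenylethyl)-[1,1'-biphenyl]-2,4-diol (racemic about the biaryl axis)
Conditions: DDQ, 1,4-dioxane, 80 °C to reflux
Reagents that add atoms: none
Why: Quinone dehydrogenation of a cyclohexane-1,3-dione to a resorcinol: DDQ should abstract hydride from C6' of the dienol tautomer and tautomerisation then aromatises ring B, erasing both stereocentres while the benzyl ethers and the ring–ring bond stay intact.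

Step 10
Reactants: 18 2',4'-bis(benzyloxy)-6'-[2-(2-methoxyphenyl)ethyl]-3,3'-dimethyl-6-(2-phenylethyl)-[1,1'-biphenyl]-2,4-diol
Product: 19 6-[2-(2-methoxyphenyl)ethyl]-3,3'-dimethyl-6'-(2-phenylethyl)-[1,1'-biphenyl]-2,2',4,4'-tetrol (racemic about the biaryl axis)
Conditions: H2 (1 atm), 10% Pd/C (palladium on carbon), EtOAc/MeOH, rt
Reagents that add atoms: none
Why: Catalytic hydrogenolysis cleaves the two aryl benzyl ethers, while the aryl methyl ether and the arenes are inert under these conditions.

Step 11
Reactants: 19 6-[2-(2-methoxyphenyl)ethyl]-3,3'-dimethyl-6'-(2-phenylethyl)-[1,1'-biphenyl]-2,2',4,4'-tetrol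
Product: 20 2-hydroxy-5-[4-hydroxy-5-methyl-3,6-dioxo-2-(2-phenylethyl)cyclohexa-1,4-dien-1-yl]-6-[2-(2-methoxyphenyl)ethyl]-3-methylcyclohexa-2,5-diene-1,4-dione (target CNP0202346.0)
Conditions: (KSO3)2NO (excess), KH2PO4 buffer, H2O/acetone, 0 °C to rt
Reagents that add atoms: potassium nitrosodisulfonate (KSO3)2NO, [K+].[K+].[O]N(S(=O)(=O)[O-])S(=O)(=O)[O-]
Why: Teuber oxidation: in each 2-methylresorcinol ring the only free position (C1, C1') is para to the C4/C4' hydroxyl, so the nitrosodisulfonate radical should oxygenate it and give the 2-hydroxy-1,4-benzoquinone in both rings without touching the anisole.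

**Compound list**

1 | 3-phenylpropanal | O=CCCc1ccccc1 | starting material
2 | diethyl (2-oxobutyl)phosphonate | CCC(=O)CP(=O)(OCC)OCC | starting material
3 | (E)-7-phenylhept-4-en-3-one | CCC(=O)/C=C/CCc1ccccc1 | intermediate
4 | 3-(2-methoxyphenyl)propanoic acid | COc1ccccc1CCC(=O)O | starting material
5 | 3-(2-methoxyphenyl)propan-1-ol | COc1ccccc1CCCO | intermediate
6 | 3-(2-methoxyphenyl)propanal | COc1ccccc1CCC=O | intermediate
7 | (E)-7-(2-methoxyphenyl)hept-4-en-3-one | CCC(=O)/C=C/CCc1ccccc1OC | intermediate
8 | triethyl ethane-1,1,2-tricarboxylate | CCOC(=O)CC(C(=O)OCC)C(=O)OCC | starting material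
9 | triethyl 3-[2-(2-methoxyphenyl)ethyl]-5-oxoheptane-1,2,2-tricarboxylate (racemic; Michael adduct, not isolated) | CCOC(=O)CC(C(=O)OCC)(C(=O)OCC)C(CCc1ccccc1OC)CC(=O)CC | intermediate
10 | ethyl 1-(2-ethoxy-2-oxoethyl)-4-hydroxy-6-[2-(2-methoxyphenyl)ethyl]-3-methyl-2-oxocyclohex-3-ene-1-carboxylate (racemic diastereomer mixture; not isolated) | CCOC(=O)CC1(C(=O)OCC)C(=O)C(C)=C(O)CC1CCc1ccccc1OC | intermediate
11 | 1-(carboxymethyl)-4-hydroxy-6-[2-(2-methoxyphenyl)ethyl]-3-methyl-2-oxocyclohex-3-ene-1-carboxylic acid (racemic diastereomer mixture; not isolated) | OC(=O)CC1(C(=O)O)C(=O)C(C)=C(O)CC1CCc1ccccc1OC | intermediate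
12 | 2-{4-hydroxy-6-[2-(2-methoxyphenyl)ethyl]-3-methyl-2-oxocyclohex-3-en-1-yl}acetic acid (racemic diastereomer mixture, trans expected) | OC(=O)CC1C(=O)C(C)=C(O)CC1CCc1ccccc1OC | intermediate
13 | 2-{2,4-dihydroxy-6-[2-(2-methoxyphenyl)ethyl]-3-methylphenyl}acetic acid (not isolated) | OC(=O)Cc1c(O)c(C)c(O)cc1CCc1ccccc1OC | intermediate
14 | methyl 2-{2,4-dihydroxy-6-[2-(2-methoxyphenyl)ethyl]-3-methylphenyl}acetate | COC(=O)Cc1c(O)c(C)c(O)cc1CCc1ccccc1OC | intermediate
15 | methyl 2-{2,4-bis(benzyloxy)-6-[2-(2-methoxyphenyl)ethyl]-3-methylphenyl}acetate | COC(=O)Cc1c(OCc2ccccc2)c(C)c(OCc2ccccc2)cc1CCc1ccccc1OC | intermediate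
16 | methyl 2-{2,4-bis(benzyloxy)-6-[2-(2-methoxyphenyl)ethyl]-3-methylphenyl}-5-oxo-3-(2-phenylethyl)heptanoate (racemic diastereomer mixture; Michael adduct, not isolated) | COC(=O)C(c1c(OCc2ccccc2)c(C)c(OCc2ccccc2)cc1CCc1ccccc1OC)C(CCc1ccccc1)CC(=O)CC | intermediate
17 | trans-6-{2,4-bis(benzyloxy)-6-[2-(2-methoxyphenyl)ethyl]-3-methylphenyl}-3-hydroxy-2-methyl-5-(2-phenylethyl)cyclohex-2-en-1-one (racemic, one enantiomer drawn) | O=C1C(C)=C(O)C[C@H](CCc2ccccc2)[C@H]1c1c(OCc2ccccc2)c(C)c(OCc2ccccc2)cc1CCc1ccccc1OC | intermediate
18 | 2',4'-bis(benzyloxy)-6'-[2-(2-methoxyphenyl)ethyl]-3,3'-dimethyl-6-(2-phenylethyl)-[1,1'-biphenyl]-2,4-diol (racemic axis) | COc1ccccc1CCc1cc(OCc2ccccc2)c(C)c(OCc2ccccc2)c1-c1c(CCc2ccccc2)cc(O)c(C)c1O | intermediate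
19 | 6-[2-(2-methoxyphenyl)ethyl]-3,3'-dimethyl-6'-(2-phenylethyl)-[1,1'-biphenyl]-2,2',4,4'-tetrol (racemic axis) | COc1ccccc1CCc1cc(O)c(C)c(O)c1-c1c(CCc2ccccc2)cc(O)c(C)c1O | intermediate
20 | 2-hydroxy-5-[4-hydroxy-5-methyl-3,6-dioxo-2-(2-phenylethyl)cyclohexa-1,4-dien-1-yl]-6-[2-(2-methoxyphenyl)ethyl]-3-methylcyclohexa-2,5-diene-1,4-dione (no stereocentre; axis unspecified) | COc1ccccc1CCC1=C(C2=C(CCc3ccccc3)C(=O)C(O)=C(C)C2=O)C(=O)C(C)=C(O)C1=O | target

**Step count and risks**

Total: 11 steps. Longest linear sequence: 10 steps (4 to 20 through steps 2–11).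

Steps most likely to fail:

1. Step 8. The crowded, electron-rich benzylic enolate may add so slowly and reversibly that retro-Michael cleavage of the congested adduct and base-induced self-condensation of the enone outrun ring closure. The fallback sets out from 15 and returns at 17. Enolisation of 15 with LiN(i-Pr)2 and TMSCl in THF at −78 °C should give the ketene silyl acetal {[2-{2,4-bis(benzyloxy)-6-[2-(2-methoxyphenyl)ethyl]-3-methylphenyl}-1-methoxyethenyl]oxy}trimethylsilane F1. A Mukaiyama–Michael addition of this acetal to enone 3, promoted by TiCl4/Ti(O-i-Pr)4 in CH2Cl2 at −78 °C, forms the C5'–C6' bond irreversibly under Lewis acid control, and aqueous work-up should deliver keto ester 16 as an isolated compound. A separate Claisen closure of 16 with KOt-Bu in THF then gives 17.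

2. Step 5. Acylation may be misdirected: the C1 enolate can close a five-membered ring onto the acetate arm, an ester group can migrate, or the congested Michael adduct can revert before the six-membered closure takes place. The fallback sets out from 7 and returns at 12. Alkylation of diethyl malonate with tert-butyl bromoacetate (NaH, THF) should give 1-tert-butyl 2,2-diethyl ethane-1,2,2-tricarboxylate F2, whose acetate arm is a poor acyl acceptor. Under NaOEt in EtOH at reflux this triester and 7 should give the Michael adduct 1-tert-butyl 2,2-diethyl 3-[2-(2-methoxyphenyl)ethyl]-5-oxoheptane-1,2,2-tricarboxylate F3. The only Claisen closure then open leads to ethyl 1-(2-tert-butoxy-2-oxoethyl)-4-hydroxy-6-[2-(2-methoxyphenyl)ethyl]-3-methyl-2-oxocyclohex-3-ene-1-carboxylate F4. Hot aqueous HCl in AcOH removes the tert-butyl group, hydrolyses the keto ester and decarboxylates to 12.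

3. Step 9. Dehydrogenation may be slow because only the minor dienol tautomer donates hydride, and the oxidant may instead abstract hydride from the benzylic CH2 groups of the electron-rich arenes or add to the dione. The fallback sets out from 17 and returns at 19. Heating 17 with 10% Pd/C in refluxing mesitylene under a nitrogen sweep should dehydrogenate ring B catalytically, without a hydride-abstracting oxidant, to give 18. After cooling and dilution with EtOAc/MeOH, hydrogen is admitted to the same catalyst to complete the debenzylation to 19. Any benzyl ether cleavage by the liberated hydrogen only anticipates step 10, and any chain dehydrogenation is reversed in the hydrogenation. This detour creates no new compound (F0).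

**Further compounds**

F1 | step 8 | {[2-{2,4-bis(benzyloxy)-6-[2-(2-methoxyphenyl)ethyl]-3-methylphenyl}-1-methoxyethenyl]oxy}trimethylsilane (E/Z mixture) | COC(O[Si](C)(C)C)=Cc1c(OCc2ccccc2)c(C)c(OCc2ccccc2)cc1CCc1ccccc1OC
F2 | step 5 | 1-tert-butyl 2,2-diethyl ethane-1,2,2-tricarboxylate | CCOC(=O)C(CC(=O)OC(C)(C)C)C(=O)OCC
F3 | step 5 | 1-tert-butyl 2,2-diethyl 3-[2-(2-methoxyphenyl)ethyl]-5-oxoheptane-1,2,2-tricarboxylate (racemic) | CCOC(=O)C(CC(=O)OC(C)(C)C)(C(=O)OCC)C(CCc1ccccc1OC)CC(=O)CC
F4 | step 5 | ethyl 1-(2-tert-butoxy-2-oxoethyl)-4-hydroxy-6-[2-(2-methoxyphenyl)ethyl]-3-methyl-2-oxocyclohex-3-ene-1-carboxylate (racemic diastereomer mixture) | CCOC(=O)C1(CC(=O)OC(C)(C)C)C(=O)C(C)=C(O)CC1CCc1ccccc1OC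
F0 | step 9 | none | none
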